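Target 19 ⇐ tricyclic lactone 14 (by decarboxylation, SN2 ether cleavage, O6 acylation and loss of HBr); in 14 the future methylene carbon C13 is held as a CH2 bridge to the C6 oxygen.
14 ⇐ malonate ether 11 by an oxidative radical-polar double annulation across C7=C8: C11 adds to C7, then an ester oxygen closes on C8.
Enabling feature: on the six-membered ring C5–C10 the C6 oxygen, the C7–C11 bond and the C8 lactone oxygen are contiguous and all β, and C13 lies 1,3 to the C6 oxygen. C13 can therefore act as a one-carbon tether (temporary tetrahydrofuran C6–O–C13–C11–C7) cis-fused to the γ-lactone (C7–C11–C12–O–C8).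
11 ⇐ allylic alcohol 9 + di-tert-butyl methylenemalonate; 9 ⇐ enone 8 (CBS reduction) ⇐ cyclohexene 7 (allylic oxidation) ⇐ Diels–Alder adduct 6 (double methylenation).
6 ⇐ catalytic asymmetric Diels–Alder reaction of (E)-enal 4 with 1-acetoxybutadiene (sets C5, C9, C10). Ring order: cyclohexene; then tetrahydrofuran and γ-lactone together; then the tetrahydrofuran is reopened.

Key step: step 8

Remarks
Numbering and faces: elemane numbering is used. The ring is C5–C10; C1=C2 is the vinyl group and C14 the methyl group on C10; C4(=C3)–C15 is the 2-propenyl unit on C5; C11(=C13)–C12 is the lactone acrylate unit on C7. β is the ring face that carries the C10 methyl group.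
Assumption: the oxazaborolidinium catalyst made from (S)-α,α-diphenylprolinol is taken to give the enantiomer drawn for 6, as the usual model for α-substituted enals predicts; if the sense were opposite, the catalyst from the (R)-amino alcohol would be used.
Assumption: (E)-1-acetoxybuta-1,3-diene (sold as an E/Z mixture, of which only the E isomer should react) and di-tert-butyl methylenemalonate are bought.

Step 1
Reactants: 1 2-methylprop-1-en-1-ylmagnesium bromide; 2 acetoxyacetyl chloride
Product: 3 4-methyl-2-oxopent-3-en-1-yl acetate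
Conditions: Fe(acac)3 (3 mol %), THF, −78 °C, slow addition of 1 to 2
Reagents that add atoms: none
Why: Iron-catalysed acylation of a Grignard reagent by an acid chloride is much faster at −78 °C than attack on the acetate or on the product ketone, so the β,β-dimethyl enone that already carries the C15 acetoxy group should form, with no stereocentre involved.

Step 2
Reactants: 3 4-methyl-2-oxopent-3-en-1-yl acetate
Product: 4 (E)-5-acetoxy-2-methyl-4-oxopent-2-enal
Conditions: SeO2 (1.2 equiv), 1,4-dioxane, trace H2O, 90 °C
Reagents that add atoms: selenium dioxide O=[Se]=O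
Why: Allylic oxidation with SeO2 (ene reaction then [2,3]-sigmatropic shift, Riley type) attacks the methyl group trans to the acyl substituent of the trisubstituted alkene and carries it to the aldehyde, which should give the (E)-enal with CHO and acyl trans.

Step 3
Reactants: 4 (E)-5-acetoxy-2-methyl-4-oxopent-2-enal; 5 (E)-buta-1,3-dien-1-yl acetate
Product: 6 2-acetoxy-6-(acetoxyacetyl)-1-methylcyclohex-3-ene-1-carbaldehyde (9α-OAc cis to the 10α-CHO; 10β-methyl; 5β-acyl trans to CHO)
Conditions: oxazaborolidinium triflimide catalyst from (S)-α,α-diphenylprolinol, tri(o-tolyl)boroxine and HNTf2 (20 mol %), 5 (3 equiv of the E/Z mixture), CH2Cl2, −78 → −20 °C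
Reagents that add atoms: none
Why: In this Lewis-acid-catalysed endo Diels–Alder reaction the catalyst binds the formyl group, so the unsubstituted diene terminus bonds to C5 (β to CHO) and the acetoxy-bearing terminus to C10; the (E)-geometry of 4 places the C5 acyl group trans to CHO, the formyl-endo approach places the C9 acetoxy group cis to CHO, and the chiral catalyst selects the enal face and so the absolute configuration at C5, C9 and C10.

Step 4
Reactants: 6 2-acetoxy-6-(acetoxyacetyl)-1-methylcyclohex-3-ene-1-carbaldehyde
Product: 7 9α,15-diacetoxy-11,12,13-trinorelema-1,3,7-triene [6-(3-acetoxyprop-1-en-2-yl)-1-ethenyl-1-methylcyclohex-3-en-2-yl acetate]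
Conditions: Zn, CH2Br2, TiCl4 (preformed reagent, 4 equiv), THF/CH2Cl2, 0 °C → rt
Reagents that add atoms: dibromomethane BrCBr
Why: The non-basic Takai–Lombardo methylenation should convert both the hindered neopentyl aldehyde (to the C10 vinyl group) and the enolisable α-acetoxy ketone (to the C4=C3 methylene) without epimerising C5 or touching the acetates, and it creates no stereocentre.

Step 5
Reactants: 7 9α,15-diacetoxy-11,12,13-trinorelema-1,3,7-triene
Product: 8 9α,15-diacetoxy-11,12,13-trinorelema-1,3,7-trien-6-one
Conditions: Rh2(cap)4 (dirhodium tetrakis(caprolactamate), 1 mol %), t-BuOOH (70 % in water, 5 equiv), NaHCO3, CH2Cl2, rt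
Reagents that add atoms: tert-butyl hydroperoxide CC(C)(C)OO
Why: In this catalytic allylic C–H oxidation the tert-butylperoxyl radical should abstract hydrogen from the only unhindered ring allylic methylene (C6) and the mixed peroxide collapses to the enone, because C9–H is deactivated by its acetoxy group and shielded by the quaternary C10 and the C8 end of the allyl radical is the more hindered; no stereocentre is formed.

Step 6
Reactants: 8 9α,15-diacetoxy-11,12,13-trinorelema-1,3,7-trien-6-one
Product: 9 9α,15-diacetoxy-11,12,13-trinorelema-1,3,7-trien-6β-ol (6R; OH cis to the C5 side chain and trans to the 9α-OAc)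
Conditions: (S)-2-methyl-CBS-oxazaborolidine (20 mol %), catecholborane (1.5 equiv), toluene, −78 °C
Reagents that add atoms: none
Why: The CBS reduction is 1,2-selective for enones and, with the branched C5 carbon as the large group, should deliver hydride to the α-face, which is also the face anti to the C5 substituent (matched case), setting the 6β (6R) carbinol.

Step 7
Reactants: 9 9α,15-diacetoxy-11,12,13-trinorelema-1,3,7-trien-6β-ol; 10 di-tert-butyl methylenemalonate
Product: 11 di-tert-butyl 2-{[(9α,15-diacetoxy-11,12,13-trinorelema-1,3,7-trien-6β-yl)oxy]methyl}propanedioate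
Conditions: NaH (10 mol %), 10 (1.5 equiv), THF, −20 → 0 °C; AcOH quench
Reagents that add atoms: none
Why: Alkoxide-initiated oxa-Michael addition to the doubly activated but sterically stabilised methylenemalonate should install the O6–C13H2–C11 tether, the chain being carried by proton transfer from 9 to the malonate anion, with the C6 configuration untouched.

Step 8
Reactants: 11 di-tert-butyl 2-{[(9α,15-diacetoxy-11,12,13-trinorelema-1,3,7-trien-6β-yl)oxy]methyl}propanedioate
Product: 14 tert-butyl 9α,15-diacetoxy-6β,13-epoxyelema-1,3-dien-8β,12-olide-11-carboxylate, via malonyl radical 12 (not isolated), via cyclised C8 radical 13 (not isolated)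
Conditions: Mn(OAc)3·2H2O (2.2 equiv), Cu(OAc)2·H2O (0.5 equiv), degassed AcOH, 70 °C
Reagents that add atoms: none
Why: Manganese triacetate oxidises the malonate C–H of 11 through its manganese enolate to the electrophilic C11 radical 12, which adds 5-exo-trig to C7 of the C7=C8 bond and closes the tetrahydrofuran (C6–O–C13–C11–C7); the secondary C8 radical 13 is then oxidised by divalent copper and captured 5-exo by the carbonyl oxygen of the syn tert-butyl ester, which loses 2-methylpropene and closes the γ-lactone (C7–C11–C12–O–C8). The closest known reaction type is the Mn(OAc)3/Cu(OAc)2 oxidative free-radical cyclisation of unsaturated malonates ending in lactonisation (oxidative double annulation). C7 is set by the tether, which hangs from the β-oxygen on C6 and can reach only the β-face, so the tetrahydrofuran is cis-fused; C8 is set because the lactone can only be cis-fused to that bicycle, so oxygen enters β, anti to the 9α-acetoxy group; C11 is fixed by its membership in both five-membered rings and is removed later. The step needs 5-exo attack at C7 rather than 6-endo attack at C8 or 7-endo attack on the 2-propenyl group, and lactonisation rather than β-hydride elimination; the short tether, the faster 5-exo closure and the ester carbonyl held over C8 should secure these. The quaternary C11 of 14 cannot be enolised, which should protect the product from further oxidation.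

Step 9
Reactants: 14 tert-butyl 9α,15-diacetoxy-6β,13-epoxyelema-1,3-dien-8β,12-olide-11-carboxylate
Product: 16 9α,15-diacetoxy-6β,13-epoxyelema-1,3-dien-8β,12-olide, via carboxylic acid 15 (not isolated)
Conditions: TFA/CH2Cl2 (1:4), 0 °C → rt; evaporate; toluene, 110 °C
Reagents that add atoms: none
Why: Acidolysis of the tert-butyl ester and thermal decarboxylation of the malonic-type acid through the lactone enol should give the C11–H lactone, whose C11 hydrogen can only sit on the exo face because both five-membered rings must stay cis-fused.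

Step 10
Reactants: 16 9α,15-diacetoxy-6β,13-epoxyelema-1,3-dien-8β,12-olide
Product: 17 9α,15-diacetoxy-13-bromo-6β-hydroxyelema-1,3-dien-8β,12-olide
Conditions: Me2BBr (2.5 equiv), Et3N (0.2 equiv), CH2Cl2, −78 → 0 °C; aq NaHCO3
Reagents that add atoms: bromodimethylborane CB(C)Br
Why: In this Lewis-acid-assisted SN2 cleavage of the cyclic ether, boron binds O6 and bromide should attack the primary C13 rather than the secondary C6 flanked by two tertiary carbons, which opens the temporary ring and keeps the C6–O bond and its β configuration.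

Step 11
Reactants: 17 9α,15-diacetoxy-13-bromo-6β-hydroxyelema-1,3-dien-8β,12-olide
Product: 19 9α,15-diacetoxy-6β-(2-methylpropanoyloxy)elema-1,3,11(13)-trien-8β,12-olide (CNP0500052.1), via bromo isobutyrate 18 (not isolated)
Conditions: (i-PrCO)2O (2 equiv), DMAP (10 mol %), pyridine, CH2Cl2, 0 °C → rt; then DBU (1.5 equiv), 0 °C
Reagents that add atoms: 2-methylpropanoic anhydride CC(C)C(=O)OC(=O)C(C)C
Why: DMAP-catalysed acylation of the C6 hydroxyl followed by E1cB dehydrobromination of the β-bromo lactone should give the exocyclic C11=C13 methylene, with no ring stereocentre affected and the C11 stereocentre removed.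

Compound list
1 | 2-methylprop-1-en-1-ylmagnesium bromide | CC(C)=C[Mg]Br | starting material
2 | acetoxyacetyl chloride | CC(=O)OCC(=O)Cl | starting material
3 | 4-methyl-2-oxopent-3-en-1-yl acetate | CC(C)=CC(=O)COC(C)=O | intermediate
4 | (E)-5-acetoxy-2-methyl-4-oxopent-2-enal | O=C/C(C)=C/C(=O)COC(C)=O | intermediate
5 | (E)-buta-1,3-dien-1-yl acetate | C=C/C=C/OC(C)=O | starting material
6 | 2-acetoxy-6-(acetoxyacetyl)-1-methylcyclohex-3-ene-1-carbaldehyde (9α-OAc cis to 10α-CHO; 10β-Me; 5β-acyl) | O=C[C@]1(C)[C@H](OC(C)=O)C=CC[C@H]1C(=O)COC(C)=O | intermediate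
7 | 9α,15-diacetoxy-11,12,13-trinorelema-1,3,7-triene | C=C[C@]1(C)[C@H](OC(C)=O)C=CC[C@H]1C(=C)COC(C)=O | intermediate
8 | 9α,15-diacetoxy-11,12,13-trinorelema-1,3,7-trien-6-one | C=C[C@]1(C)[C@H](OC(C)=O)C=CC(=O)[C@H]1C(=C)COC(C)=O | intermediate
9 | 9α,15-diacetoxy-11,12,13-trinorelema-1,3,7-trien-6β-ol | C=C[C@]1(C)[C@H](OC(C)=O)C=C[C@@H](O)[C@H]1C(=C)COC(C)=O | intermediate
10 | di-tert-butyl methylenemalonate | C=C(C(=O)OC(C)(C)C)C(=O)OC(C)(C)C | starting material
11 | di-tert-butyl 2-{[(9α,15-diacetoxy-11,12,13-trinorelema-1,3,7-trien-6β-yl)oxy]methyl}propanedioate | C=C[C@]1(C)[C@H](OC(C)=O)C=C[C@@H](OCC(C(=O)OC(C)(C)C)C(=O)OC(C)(C)C)[C@H]1C(=C)COC(C)=O | intermediate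
12 | C11 malonyl radical of 11 | C=C[C@]1(C)[C@H](OC(C)=O)C=C[C@@H](OC[C](C(=O)OC(C)(C)C)C(=O)OC(C)(C)C)[C@H]1C(=C)COC(C)=O | intermediate
13 | C8 radical of tert-butyl 9α,15-diacetoxy-11-(tert-butoxycarbonyl)-6β,13-epoxyelema-1,3-dien-12-oate (after 5-exo closure) | C=C[C@]1(C)[C@H](OC(C)=O)[CH][C@@H]2[C@@H](OCC2(C(=O)OC(C)(C)C)C(=O)OC(C)(C)C)[C@H]1C(=C)COC(C)=O | intermediate
14 | tert-butyl 9α,15-diacetoxy-6β,13-epoxyelema-1,3-dien-8β,12-olide-11-carboxylate | C=C[C@]1(C)[C@H](OC(C)=O)[C@H]2OC(=O)[C@@]3(C(=O)OC(C)(C)C)CO[C@H]([C@@H]23)[C@H]1C(=C)COC(C)=O | intermediate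
15 | 9α,15-diacetoxy-6β,13-epoxyelema-1,3-dien-8β,12-olide-11-carboxylic acid | C=C[C@]1(C)[C@H](OC(C)=O)[C@H]2OC(=O)[C@@]3(C(=O)O)CO[C@H]([C@@H]23)[C@H]1C(=C)COC(C)=O | intermediate
16 | 9α,15-diacetoxy-6β,13-epoxyelema-1,3-dien-8β,12-olide | C=C[C@]1(C)[C@H](OC(C)=O)[C@H]2OC(=O)[C@H]3CO[C@H]([C@@H]23)[C@H]1C(=C)COC(C)=O | intermediate
17 | 9α,15-diacetoxy-13-bromo-6β-hydroxyelema-1,3-dien-8β,12-olide | C=C[C@]1(C)[C@H](OC(C)=O)[C@H]2OC(=O)[C@@H](CBr)[C@H]2[C@@H](O)[C@H]1C(=C)COC(C)=O | intermediate
18 | 9α,15-diacetoxy-13-bromo-6β-(2-methylpropanoyloxy)elema-1,3-dien-8β,12-olide | C=C[C@]1(C)[C@H](OC(C)=O)[C@H]2OC(=O)[C@@H](CBr)[C@H]2[C@@H](OC(=O)C(C)C)[C@H]1C(=C)COC(C)=O | intermediate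
19 | 9α,15-diacetoxy-6β-(2-methylpropanoyloxy)elema-1,3,11(13)-trien-8β,12-olide (CNP0500052.1) | C=C[C@]1(C)[C@H](OC(C)=O)[C@H]2OC(=O)C(=C)[C@H]2[C@@H](OC(=O)C(C)C)[C@H]1C(=C)COC(C)=O | target

Total step count: 11. Longest linear sequence: 11 steps (1 and 2 to 19); 5 and 10 enter as purchased building blocks.

Steps most likely to fail

Step 8 (key step). The C8 radical may end in β-hydride elimination from the organocopper species instead of lactonisation, may undergo a 1,2-acetoxy shift from C9, or the malonyl radical may close 7-endo onto the 2-propenyl group. The fallback separates radical C–C bond formation from ionic C–O bond formation and sets out from 11. α-Iodination (N-iodosuccinimide, Et3N, CH2Cl2, 0 °C) should give di-tert-butyl 2-iodo-2-{[(9α,15-diacetoxy-11,12,13-trinorelema-1,3,7-trien-6β-yl)oxy]methyl}propanedioate F2. Iodine atom-transfer radical cyclisation (Et3B, air, benzene, rt) should give tert-butyl 9α,15-diacetoxy-11-(tert-butoxycarbonyl)-6β,13-epoxy-8α-iodoelema-1,3-dien-12-oate F3, with iodine delivered to the open α-face anti to the new ring. Heating (toluene, 100 °C) should let the syn ester carbonyl oxygen displace iodide with inversion (5-exo-tet) and lose the tert-butyl group, which rejoins the route at 14.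

Step 5. Hydrogen abstraction may occur at other allylic sites (the tertiary C5–H beside the 2-propenyl group, or C9–H), or the allyl radical may be trapped at C8 to give the transposed enone. The fallback uses a pericyclic allylic hydroxylation and sets out from 7. SeO2 (0.5 equiv) with t-BuOOH (3 equiv) in CH2Cl2 at rt (ene reaction then [2,3]-sigmatropic shift, which keeps the double bond at C7=C8) should give 9α,15-diacetoxy-11,12,13-trinorelema-1,3,7-trien-6-ol F1 as a mixture of C6 epimers. Dess–Martin oxidation (CH2Cl2, NaHCO3, rt) then converges both epimers on enone 8, where the route is rejoined.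

Step 10. Bromide may attack C6 instead of C13, or the Lewis acid may ionise the allylic C15 acetate. The fallback opens the ring by base and sets out from 16. LiHMDS (1.1 equiv, THF, −78 → −20 °C) should form the lactone enolate, which expels the C13–O6 alkoxide (E1cB β-elimination); an AcOH quench at −78 °C gives 9α,15-diacetoxy-6β-hydroxyelema-1,3,11(13)-trien-8β,12-olide F4. Acylation with 2-methylpropanoic anhydride (DMAP, pyridine, CH2Cl2, 0 °C) then gives the target, so the route is rejoined at 19.

Further compounds
F1 | step 5 | 9α,15-diacetoxy-11,12,13-trinorelema-1,3,7-trien-6-ol (both C6 epimers) | C=C[C@]1(C)[C@H](OC(C)=O)C=CC(O)[C@H]1C(=C)COC(C)=O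
F2 | step 8 | di-tert-butyl 2-iodo-2-{[(9α,15-diacetoxy-11,12,13-trinorelema-1,3,7-trien-6β-yl)oxy]methyl}propanedioate | C=C[C@]1(C)[C@H](OC(C)=O)C=C[C@@H](OCC(I)(C(=O)OC(C)(C)C)C(=O)OC(C)(C)C)[C@H]1C(=C)COC(C)=O
F3 | step 8 | tert-butyl 9α,15-diacetoxy-11-(tert-butoxycarbonyl)-6β,13-epoxy-8α-iodoelema-1,3-dien-12-oate | C=C[C@]1(C)[C@H](OC(C)=O)[C@H](I)[C@@H]2[C@@H](OCC2(C(=O)OC(C)(C)C)C(=O)OC(C)(C)C)[C@H]1C(=C)COC(C)=O
F4 | step 10 | 9α,15-diacetoxy-6β-hydroxyelema-1,3,11(13)-trien-8β,12-olide | C=C[C@]1(C)[C@H](OC(C)=O)[C@H]2OC(=O)C(=C)[C@H]2[C@@H](O)[C@H]1C(=C)COC(C)=O
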